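A closed, stirred vessel holds a racemate, a single-handed catalyst and a partner. Plan by counting turnovers.

| flask | left-handed substrate | right-handed substrate | partner | protic impurity | free catalyst | remark | time |
|---|---|---|---|---|---|---|---|
| alder | 0.046 M | 0.046 M | 0.069 M | 4.6 mM | 0.46 mM | run made earlier |  |
| maple | 0.046 M | 0.046 M | 0.10 M | 4.6 mM | 0.46 mM | run made earlier |  |
| violet | 0.046 M | 0.046 M | 0.138 M | 4.60 mM | 0.46 mM |  | 6.0 min |
| grey | 0.046 M | 0.046 M | 0.138 M | 4.60 mM | 0.46 mM |  | 20 min |

- alder (time / min: left-handed product / %, right-handed product / %): 0.250: 2, 1; 0.500: 7, 0; 1.00: 14, 3; 2.00: 23, 0; 4.00: 31, 3
- maple (time / min: left-handed product / %, right-handed product / %): 0.667: 14, 1; 1.33: 23, 1; 2.00: 33, 3; 3.00: 42, 2; 4.00: 48, 4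

(readings scatter by 2 percentage points)

- free catalyst is single-handed; left-handed substrate and right-handed substrate are mirror images of each other, charged as a racemate, each of them at the stated concentration
- the earlier runs were read with a standard deviation of 2 percentage points
- reactions considered so far: free catalyst + left-handed substrate <-> catalyst intermediate A; free catalyst + right-handed substrate <-> catalyst intermediate B; partner + catalyst intermediate A -> free catalyst + left-handed product; partner + catalyst intermediate B -> free catalyst + right-handed product; partner -> decomposition product; partner + protic impurity -> quenched reagent; 2 free catalyst -> spent catalyst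
- an excess is the difference of the two amounts in percent of their sum
- an excess is below zero if the other one leads

1. which of the two ends with the higher excess of left-handed product over right-handed product in the product ("neither" if they lie within 2 percentage points) (violet / grey / neither)
2. excess of left-handed product over right-handed product in the product at the end, violet
3. excess of left-handed product over right-handed product in the product at the end, grey

1. Read alder's first minute: 14% left-handed product is 28.0 min⁻¹ per catalyst (the turnover frequency), as a reading.

2. Scale that with partner less protic impurity, multiply by the time, and divide by left-handed substrate per catalyst, 100. Violet gives 3.48, grey 11.6. Call this the turnover count: turnovers at that first rate by that time over turnovers the left-handed substrate demands.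

3. Test it. Alder at 4.00 min counts 1.12 and reads 31% left-handed product, against a ceiling of 50.0%. Maple at 4.00 min counts 1.66 and reads 48%. So take maple's count as the mark, not one.

4. Both flasks pass the mark, and grey's count is higher. Further product there can be right-handed, which lowers the excess, so I expect violet above grey, both under the excess read from maple's last readings, 84.6%. One number gives this order but not the size of the drop: no reading shows the right-handed rate past the mark.

The forecast says violet, with 58% for violet and 43% for grey, and says the right-handed substrate “slows as activity dies”.

The flask gives violet: 59.0% against 31.9%, a higher excess in violet.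

    free catalyst + left-handed substrate ⇌ catalyst intermediate A (K = 300 M⁻¹, k = 3400 M⁻¹ s⁻¹)
    free catalyst + right-handed substrate ⇌ catalyst intermediate B (K = 56.0 M⁻¹, k = 5200 M⁻¹ s⁻¹)
    partner + catalyst intermediate A → free catalyst + left-handed product (k = 9.30 M⁻¹ s⁻¹)
    partner + catalyst intermediate B → free catalyst + right-handed product (k = 2.00 M⁻¹ s⁻¹)
    partner → decomposition product (k = 7.70 × 10⁻⁶ s⁻¹)
    partner + protic impurity → quenched reagent (k = 4.90 M⁻¹ s⁻¹)
    2 free catalyst → spent catalyst (k = 26.0 M⁻¹ s⁻¹)

Grey ends with left-handed product 50.0%, right-handed product 25.8% and 79.2% of its catalyst spent. Violet's count at 3.00 min is 1.74, beside the mark of 1.66, and its left-handed substrate stands at 3.03%.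

Now count grey with 0.0018 M free catalyst: 45.4, further past the mark than grey, so expect a lower excess. It gives 18.7%, with left-handed product 50.0%.

(The data stem from a simulated flask with made-up constants, and the scatter is random.)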